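Megaphone acetate is cut at two bonds of its γ-acetoxy ketone array: the bond between the CHMe carbon and the benzylic C–OAc carbon, and the bond between the quaternary ring carbon C6 and the ring CH2 (C5). Both are formed in one acid-catalysed operation: 3,4,5-trimethoxybenzaldehyde adds to the Z-alkene of an alkenylcyclobutanol while a ring CH2 shifts, which turns the four-membered carbinol into a 2,2-disubstituted 4-methoxycyclopentanone and sets all four stereocentres. The precursor is the achiral cis-3-methoxycyclobutanol bearing a (2Z)-hexa-2,5-dien-3-yl group at C1. A one-carbon Ito–Saegusa enlargement and early acetylation then deliver the 4-methoxycyclohex-2-enone ring.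

Key step: step 6

Remark: the sense of induction of the chiral acid cannot be assigned in advance, so the route is written for the catalyst antipode that pairs the Si face of the alkene CHMe terminus with the Re face of the aldehyde, to be identified in a first small-scale run.

Remark: the cyclobutanol hydroxyl is deliberately left free and the alcohol is used as the pure cis isomer, because the O–H is the hydrogen-bond donor and proton relay of the key step; the Z-alkene, anti addition and the cis hydroxyl/methoxy relationship map onto the (R) quaternary carbon, (S) CHMe carbon, (R) carbinol carbon and (R) methoxy-bearing carbon of the target without any change of configuration in the precursor.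

Step 1
Reactants: 1 crotonaldehyde
Product: 2 (Z)-2-iodobut-2-enal
Conditions: I2, K2CO3, DMAP (cat.), THF/H2O (1:1), rt
Reagents that add atoms: iodine, II
Why: Baylis–Hillman-type α-iodination (conjugate addition of DMAP, iodination of the enolate, loss of DMAP) should give the more stable Z-iodoenal, in which methyl and formyl stay trans as in crotonaldehyde.

Step 2
Reactants: 2 (Z)-2-iodobut-2-enal
Product: 3 (Z)-2-iodobut-2-en-1-ol
Conditions: NaBH4, CeCl3·7H2O, MeOH, 0 °C
Reagents that add atoms: none
Why: Luche reduction should give clean 1,2-reduction of the enal and leave the alkenyl iodide and its geometry untouched.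

Step 3
Reactants: 3 (Z)-2-iodobut-2-en-1-ol
Product: 4 (Z)-1-bromo-2-iodobut-2-ene
Conditions: PBr3, Et2O, 0 °C
Reagents that add atoms: phosphorus tribromide, BrP(Br)Br
Why: bromination of the primary allylic alcohol through its phosphite ester (SN2 at the primary carbon) should keep the position and geometry of the alkene.

Step 4
Reactants: 4 (Z)-1-bromo-2-iodobut-2-ene; 5 vinylmagnesium bromide
Product: 6 (4Z)-4-iodohexa-1,4-diene
Conditions: CuI (5 mol%), THF, −30 → 0 °C
Reagents that add atoms: none
Why: copper-catalysed Grignard allylic substitution should occur at the primary allylic bromide, far more reactive than the alkenyl iodide, and at the α-carbon, because the γ-carbon is substituted and flanked by iodine (the coupling of 2-haloallyl bromides with vinylmagnesium halides is the model).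

Step 5
Reactants: 6 (4Z)-4-iodohexa-1,4-diene; 7 3-methoxycyclobutan-1-one
Product: 9 cis-1-[(2Z)-hexa-2,5-dien-3-yl]-3-methoxycyclobutan-1-ol, via alkenyllithium 8 (not isolated)
Conditions: t-BuLi (2.0 equiv), Et2O, −78 °C; then 7, −78 °C; H2O quench; chromatography to remove any trans isomer
Reagents that add atoms: none
Why: iodine–lithium exchange keeps the alkene geometry, and 1,2-addition of the alkenyllithium to the strained ketone should occur on the face anti to the 3-methoxy group, which places hydroxyl and methoxy cis (both ring centres are pseudoasymmetric, so 9 is achiral).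

Step 6
Reactants: 9 cis-1-[(2Z)-hexa-2,5-dien-3-yl]-3-methoxycyclobutan-1-ol; 10 3,4,5-trimethoxybenzaldehyde
Product: 11 (2R,4R)-2-allyl-2-[(1R,2S)-1-hydroxy-1-(3,4,5-trimethoxyphenyl)propan-2-yl]-4-methoxycyclopentan-1-one
Conditions: chiral confined Brønsted acid (BINOL-derived imidodiphosphorimidate with N-triflyl core, 5 mol%), 10 (1.5 equiv), CHCl3, 4 Å MS, −50 → −30 °C; Et3N quench
Reagents that add atoms: none
Why: Proposed new method: the confined acid hydrogen-bonds and protonates the aldehyde, the trisubstituted alkene (far more nucleophilic than the allyl group) attacks it through its CHMe terminus, and the ring CH2 lying antiperiplanar to the forming bond migrates to the developing tertiary cation while the carbinol becomes the ketone and returns its proton to the catalyst anion. The closest known reactions are Prins–pinacol cascades of acetal-derived oxocarbenium ions, confined-acid-catalysed additions of unactivated olefins and dienes to aryl aldehydes, and catalytic asymmetric halo- and protio-semipinacol expansions of 1-alkenylcyclobutanols. The cyclopentanone ring is not closed end to end but arises by ring enlargement, a suprafacial 1,2-alkyl shift that converts the four-membered carbinol into the five-membered ketone with release of strain. The carbinol carbon is set by the aldehyde face chosen by the chiral anion (Re face, aryl pointing away from the future quaternary carbon in a chair-like hydrogen-bonded array CHMe–C(aldehyde)–O···H–O–C1–C(alkene)); the CHMe carbon and the quaternary carbon follow stereospecifically from anti addition across the Z-alkene; the methoxy-bearing carbon is set by which of the two enantiotopic ring CH2 groups migrates, fixed by the rotamer that places the hydroxyl beside the Z-methyl (least allylic strain) and in hydrogen-bond contact with the aldehyde oxygen, together with the cis hydroxyl/methoxy relationship. The step needs carbon–carbon bond formation to outrun protonation of the alkene (aldehyde-free ring expansion), proton loss from the bis-allylic CH2 and ionisation of the tertiary allylic alcohol; the aldehyde as the most basic site (used in excess, and electronically close to benzaldehyde because the two meta methoxy groups offset the para one), the low temperature and the strain-driven intramolecular shift should secure this.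

Step 7
Reactants: 11 (2R,4R)-2-allyl-2-[(1R,2S)-1-hydroxy-1-(3,4,5-trimethoxyphenyl)propan-2-yl]-4-methoxycyclopentan-1-one
Product: 12 (1R,2S)-2-[(1R,4R)-1-allyl-4-methoxy-2-oxocyclopentyl]-1-(3,4,5-trimethoxyphenyl)propyl acetate
Conditions: Ac2O, Et3N, DMAP (cat.), CH2Cl2, 0 °C → rt
Reagents that add atoms: acetic anhydride, CC(=O)OC(C)=O
Why: DMAP-catalysed acyl transfer to the secondary benzylic alcohol touches no stereocentre and should drain any lactol form of the γ-hydroxy ketone through the open chain.

Step 8
Reactants: 12 (1R,2S)-2-[(1R,4R)-1-allyl-4-methoxy-2-oxocyclopentyl]-1-(3,4,5-trimethoxyphenyl)propyl acetate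
Product: 13 (1R,2S)-2-[(1R,4R)-1-allyl-4-methoxy-2-(trimethylsilyloxy)cyclopent-2-en-1-yl]-1-(3,4,5-trimethoxyphenyl)propyl acetate
Conditions: TMSOTf (1.3 equiv), Et3N (2.5 equiv), CH2Cl2, −78 → 0 °C; crude product used directly
Reagents that add atoms: trimethylsilyl trifluoromethanesulfonate, C[Si](C)(C)OS(=O)(=O)C(F)(F)F
Why: soft enolisation (silyl triflate and amine) should form the silyl enol ether toward the only α-carbon bearing hydrogen without a free enolate that could expel the β-methoxy group, the ketone being silylated far faster than the acetate in the amine-buffered medium.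

Step 9
Reactants: 13 (1R,2S)-2-[(1R,4R)-1-allyl-4-methoxy-2-(trimethylsilyloxy)cyclopent-2-en-1-yl]-1-(3,4,5-trimethoxyphenyl)propyl acetate
Product: 14 1-(trimethylsilyloxy)bicyclo[3.1.0]hexane obtained by adding CH2 across the enol ether double bond of 13 (either cis-fused cyclopropane face; other stereocentres as in 12)
Conditions: Et2Zn (2.0 equiv), CH2I2 (2.0 equiv), CH2Cl2, 0 °C
Reagents that add atoms: diiodomethane, ICI
Why: in this Furukawa-modified Simmons–Smith cyclopropanation the electron-rich silyl enol ether should react far faster than the monosubstituted allyl alkene, and the face of attack is irrelevant because both new ring-fusion centres are erased in step 10.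

Step 10
Reactants: 14 1-(trimethylsilyloxy)bicyclo[3.1.0]hexane from step 9
Product: 16 megaphone acetate, via β-chloroketone 15 (not isolated)
Conditions: FeCl3 (2.2 equiv), DMF, 0 °C → rt; then NaOAc, MeOH, 60 °C
Reagents that add atoms: none
Why: in this Ito–Saegusa ring enlargement iron(III) oxidises the siloxycyclopropane to an oxygen radical whose β-scission of the ring-fusion bond gives the six-membered β-keto radical, chlorine transfer traps it, and acetate-induced E1cB loss of HCl gives the enone without touching the quaternary or the methoxy-bearing carbon.

Compound list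
1 | crotonaldehyde, (E)-but-2-enal | C/C=C/C=O | starting material
2 | (Z)-2-iodobut-2-enal | C/C=C(\I)C=O | intermediate
3 | (Z)-2-iodobut-2-en-1-ol | C/C=C(\I)CO | intermediate
4 | (Z)-1-bromo-2-iodobut-2-ene | C/C=C(\I)CBr | intermediate
5 | vinylmagnesium bromide | C=C[Mg]Br | starting material
6 | (4Z)-4-iodohexa-1,4-diene | C/C=C(\I)CC=C | intermediate
7 | 3-methoxycyclobutan-1-one | COC1CC(=O)C1 | starting material
8 | [(2E)-hexa-2,5-dien-3-yl]lithium | C/C=C(\[Li])CC=C | intermediate (not isolated)
9 | cis-1-[(2Z)-hexa-2,5-dien-3-yl]-3-methoxycyclobutan-1-ol (hydroxyl and methoxy cis) | C/C=C(/CC=C)[C@]1(O)C[C@@H](OC)C1 | intermediate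
10 | 3,4,5-trimethoxybenzaldehyde | COc1cc(C=O)cc(OC)c1OC | starting material
11 | (2R,4R)-2-allyl-2-[(1R,2S)-1-hydroxy-1-(3,4,5-trimethoxyphenyl)propan-2-yl]-4-methoxycyclopentan-1-one | C=CC[C@]1([C@H](C)[C@@H](O)c2cc(OC)c(OC)c(OC)c2)C[C@@H](OC)CC1=O | intermediate
12 | (1R,2S)-2-[(1R,4R)-1-allyl-4-methoxy-2-oxocyclopentyl]-1-(3,4,5-trimethoxyphenyl)propyl acetate | C=CC[C@]1([C@H](C)[C@@H](OC(C)=O)c2cc(OC)c(OC)c(OC)c2)C[C@@H](OC)CC1=O | intermediate
13 | (1R,2S)-2-[(1R,4R)-1-allyl-4-methoxy-2-(trimethylsilyloxy)cyclopent-2-en-1-yl]-1-(3,4,5-trimethoxyphenyl)propyl acetate | C=CC[C@]1([C@H](C)[C@@H](OC(C)=O)c2cc(OC)c(OC)c(OC)c2)C[C@@H](OC)C=C1O[Si](C)(C)C | intermediate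
14 | siloxycyclopropane: 2-allyl-4-methoxy-1-(trimethylsilyloxy)bicyclo[3.1.0]hexan-2-yl analogue of 12, mixture of the two cis-fused cyclopropane diastereomers, other centres as in 12 | C=CC[C@]1([C@H](C)[C@@H](OC(C)=O)c2cc(OC)c(OC)c(OC)c2)C[C@@H](OC)C2CC12O[Si](C)(C)C | intermediate
15 | β-chloroketone: megaphone acetate with HCl added across C2=C3, chlorine at C3 (both C3 epimers) | C=CC[C@]1([C@H](C)[C@@H](OC(C)=O)c2cc(OC)c(OC)c(OC)c2)C[C@@H](OC)C(Cl)CC1=O | intermediate (not isolated)
16 | megaphone acetate, (1R,2S)-2-[(1R,5R)-1-allyl-5-methoxy-2-oxocyclohex-3-en-1-yl]-1-(3,4,5-trimethoxyphenyl)propyl acetate | C=CC[C@]1([C@H](C)[C@@H](OC(C)=O)c2cc(OC)c(OC)c(OC)c2)C[C@@H](OC)C=CC1=O | target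

Total step count: 10. Longest linear sequence: 10 steps (1 → 16); compounds 5, 7 and 10 enter as purchased materials.

Steps most likely to fail

Step 6. The cascade may be diverted in several ways: protonation of the alkene with aldehyde-free ring expansion, proton loss from the bis-allylic CH2 of the tertiary cation, ionisation of the tertiary allylic or of the product benzylic alcohol, or poor discrimination of the aldehyde face. The fallback makes the two bonds in separate, precedented operations. It sets out from cyclobutanol 9. A catalytic enantioselective bromonium-induced semipinacol ring expansion (N-bromosuccinimide, dimeric cinchona alkaloid catalyst such as (DHQD)2PHAL or (DHQ)2PHAL, using the pseudoenantiomer that gives the (2S,4R)-ketone, low temperature) should give the β-bromoketone F1, with the quaternary and the methoxy-bearing carbons set by the same anti addition and the same choice of ring CH2. A Takai-type cobalt-catalysed chromium(II) reaction (CrCl2, catalytic vitamin B12 or cobalt phthalocyanine, DMF) of F1 with aldehyde 10 should then form the CHMe–carbinol bond at the aldehyde only and come back to the route at hydroxy ketone 11. Because the carbon–bromine centre passes through a radical, the two side-chain centres would be under substrate (chelate) control only, and 11 would have to be separated from its side-chain epimers.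

Step 10. The β-keto radical formed on ring opening may add to the allyl group, the electron-rich arene may be oxidised by iron(III), or the siloxycyclopropane may open by protonation to an α-methyl ketone. The fallback replaces the cyclopropane fragmentation by diazo insertion and dehydrogenation. It sets out from acetate 12. Lewis-acid-promoted homologation with trimethylsilyldiazomethane (Me3Al or BF3·OEt2, CH2Cl2, −78 °C), in which the less substituted α-carbon should migrate, would give the C-silyl cyclohexanone F2. Protodesilylation on dilute acid work-up would give the saturated cyclohexanone F3. Dehydrogenation with IBX (DMSO, 70 °C) toward the only enolisable side would come back to the route at 16.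

Step 5. The small methoxy group may direct the addition insufficiently, giving cis/trans mixtures, and the basic alkenyllithium may enolise the cyclobutanone with loss of methoxide. The fallback uses a larger, temporary directing group. It sets out from iodide 6 (through alkenyllithium 8). Addition of 8 to commercial 3-(tert-butyldimethylsilyloxy)cyclobutan-1-one should give the cis silyl ether F4 with stronger anti direction. TBAF would give the cis-diol F5. Selective O-methylation of the less hindered secondary hydroxyl (NaH, 1 equiv, MeI, THF, 0 °C) would come back to the route at 9.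

Further compounds
F1 | step 6 | (2S,4R)-2-allyl-2-[(1S)-1-bromoethyl]-4-methoxycyclopentan-1-one | C=CC[C@]1([C@H](C)Br)C[C@@H](OC)CC1=O
F2 | step 10 | C-silyl cyclohexanone: 2,3-dihydromegaphone acetate carrying trimethylsilyl at C2 (either epimer) | C=CC[C@]1([C@H](C)[C@@H](OC(C)=O)c2cc(OC)c(OC)c(OC)c2)C[C@@H](OC)CC([Si](C)(C)C)C1=O
F3 | step 10 | 2,3-dihydromegaphone acetate, (1R,2S)-2-[(1R,5S)-1-allyl-5-methoxy-2-oxocyclohexyl]-1-(3,4,5-trimethoxyphenyl)propyl acetate | C=CC[C@]1([C@H](C)[C@@H](OC(C)=O)c2cc(OC)c(OC)c(OC)c2)C[C@@H](OC)CCC1=O
F4 | step 5 | cis-3-(tert-butyldimethylsilyloxy)-1-[(2Z)-hexa-2,5-dien-3-yl]cyclobutan-1-ol | C/C=C(/CC=C)[C@]1(O)C[C@@H](O[Si](C)(C)C(C)(C)C)C1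
F5 | step 5 | cis-1-[(2Z)-hexa-2,5-dien-3-yl]cyclobutane-1,3-diol | C/C=C(/CC=C)[C@]1(O)C[C@@H](O)C1
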